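**Plan**

- Numbering: ring A is the oxane (O1, C2 gem-dimethyl, C3 bromine, C6 methyl). Ring B is the cyclohexane C1'–C6' (C1' on C6, C3' bromine, C4' chlorine and methyl).
- Retrosynthesis: (a) ring B is cut at C5'–C6' (ring-closing metathesis, then saturation); (b) C3'–Br and C4'–Cl go back to an open-chain (Z)-trisubstituted allylic alcohol; (c) C1'–C2' is cut by a Johnson–Claisen transform; (d) ring A is cut at O1–C2 and C3–Br back to (R)-linalool.
- Forward: ring A first (bromoetherification), then the chain is grown from its vinyl group (ozonolysis, Wittig, CBS reduction, Claisen, Still–Gennari), the Br/Cl pair is set on the open chain, and ring B is closed last.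
- Enabling feature: C5'–C6' is the only bond of ring B that touches none of its stereocentres (C1', C3', C4'), and C4' is quaternary. BrCl addition to a preformed cyclohexene would add diaxially and give the C1' epimer, so the trans-diequatorial Br/Cl pair is fixed by anti addition to an open-chain (Z)-alkene and only then enclosed.
- Stereochemistry: C6 from (R)-linalool; C3 from chair bromoetherification (epimers separated); C1' from (R)-CBS reduction and suprafacial chirality transfer in the Claisen step; C3'/C4' from catalyst-controlled anti bromochlorination.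

Key step: step 12

Remark: commercial (R)-(−)-linalool of high enantiomeric purity is assumed; for step 9 the enantiomer of the chiral ligand is assumed to be the one that, in a trial on a simple (Z)-2-methylalk-2-en-1-ol, delivers bromine and chlorine in the (2R,3R) sense.

**Route**

Step 1
Reactants: 1 (R)-(−)-linalool, (3R)-3,7-dimethylocta-1,6-dien-3-ol
Product: 2 (3S,6R)-3-bromo-6-ethenyl-2,2,6-trimethyloxane (Br trans to vinyl)
Conditions: NBS (1.1 equiv), CH2Cl2, 0 °C, dark; chromatographic separation of the C3 epimers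
Reagents that add atoms: N-bromosuccinimide O=C1CCC(=O)N1Br
Why: Bromoetherification, in which NBS forms the bromonium ion at the electron-rich trisubstituted alkene and the tertiary hydroxyl opens it at the tertiary carbon (Markovnikov, 6-endo) through a chair with bromine equatorial, so that C6 is inherited from (R)-linalool while C3 should form as both epimers (vinyl and methyl at C6 are of similar size), from which 2 is separated.

Step 2
Reactants: 2 (3S,6R)-3-bromo-6-ethenyl-2,2,6-trimethyloxane
Product: 4 (2R,5S)-5-bromo-2,6,6-trimethyloxane-2-carbaldehyde, via ozonide 3 (not isolated)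
Conditions: O3, CH2Cl2, −78 °C; then PPh3, −78 °C to rt
Reagents that add atoms: ozone [O-][O+]=O
Why: Ozonolysis with reductive work-up, in which the only alkene is converted by cycloaddition and cycloreversion into ozonide 3 and then reduced to the aldehyde, whose quaternary α-carbon cannot epimerise and whose C–Br bond is inert to ozone.

Step 3
Reactants: 4 (2R,5S)-5-bromo-2,6,6-trimethyloxane-2-carbaldehyde; 5 1-(triphenyl-λ5-phosphanylidene)propan-2-one
Product: 6 (3E)-4-[(2R,5S)-5-bromo-2,6,6-trimethyloxan-2-yl]but-3-en-2-one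
Conditions: 5 (1.5 equiv), toluene, 100 °C
Reagents that add atoms: 1-(triphenyl-λ5-phosphanylidene)propan-2-one CC(=O)C=P(c1ccccc1)(c1ccccc1)c1ccccc1
Why: Wittig olefination with a stabilised ylide, which should give the (E)-enone and tolerates the hindered, non-enolisable aldehyde.

Step 4
Reactants: 6 (3E)-4-[(2R,5S)-5-bromo-2,6,6-trimethyloxan-2-yl]but-3-en-2-one
Product: 7 (2S,3E)-4-[(2R,5S)-5-bromo-2,6,6-trimethyloxan-2-yl]but-3-en-2-ol
Conditions: (R)-Me-CBS, i.e. (R)-1-methyl-3,3-diphenyltetrahydro-1H,3H-pyrrolo[1,2-c][1,3,2]oxazaborole (15 mol%), BH3·SMe2, THF, −30 °C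
Reagents that add atoms: none
Why: Corey–Bakshi–Shibata reduction, in which the (R)-oxazaborolidine holds borane and the ketone so that hydride reaches the carbonyl face that keeps the larger alkenyl group away from the catalyst, setting the (S)-carbinol centre by reagent control with 1,2-reduction only.

Step 5
Reactants: 7 (2S,3E)-4-[(2R,5S)-5-bromo-2,6,6-trimethyloxan-2-yl]but-3-en-2-ol; 8 triethyl orthoacetate
Product: 10 ethyl (3S,4E)-3-[(2R,5S)-5-bromo-2,6,6-trimethyloxan-2-yl]hex-4-enoate, via ketene acetal 9 (not isolated)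
Conditions: MeC(OEt)3 (excess), EtCO2H (cat.), 140 °C, ethanol distilled off
Reagents that add atoms: triethyl orthoacetate CCOC(C)(OCC)OCC
Why: Johnson–Claisen rearrangement, in which orthoester exchange and loss of ethanol give ketene acetal 9, whose [3,3] shift through a chair with the carbinol methyl equatorial forms the C1'–C2' bond on the face from which the C–O bond leaves, so that the (S)-carbinol configuration is transferred to C1' and the new alkene is E.

Step 6
Reactants: 10 ethyl (3S,4E)-3-[(2R,5S)-5-bromo-2,6,6-trimethyloxan-2-yl]hex-4-enoate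
Product: 11 (3S,4E)-3-[(2R,5S)-5-bromo-2,6,6-trimethyloxan-2-yl]hex-4-enal
Conditions: i-Bu2AlH (1.1 equiv), CH2Cl2, −78 °C; aqueous potassium sodium tartrate work-up
Reagents that add atoms: none
Why: Partial reduction of the ester with i-Bu2AlH at low temperature, where the aluminium hemiacetal survives until work-up and C1', being β to the carbonyl, is not at risk.

Step 7
Reactants: 11 (3S,4E)-3-[(2R,5S)-5-bromo-2,6,6-trimethyloxan-2-yl]hex-4-enal; 12 ethyl 2-[bis(2,2,2-trifluoroethoxy)phosphoryl]propanoate
Product: 13 ethyl (2Z,5S,6E)-5-[(2R,5S)-5-bromo-2,6,6-trimethyloxan-2-yl]-2-methylocta-2,6-dienoate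
Conditions: 12, KN(SiMe3)2, 18-crown-6, THF, −78 °C
Reagents that add atoms: ethyl 2-[bis(2,2,2-trifluoroethoxy)phosphoryl]propanoate CCOC(=O)C(C)P(=O)(OCC(F)(F)F)OCC(F)(F)F
Why: Still–Gennari olefination, in which the electron-poor phosphonate with a dissociated potassium counter-ion eliminates fast from the kinetic adduct and should give the (Z)-2-methyl enoate, the geometry that places the future ring carbons C2' and C5' cis on the C3'=C4' bond.

Step 8
Reactants: 13 ethyl (2Z,5S,6E)-5-[(2R,5S)-5-bromo-2,6,6-trimethyloxan-2-yl]-2-methylocta-2,6-dienoate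
Product: 14 (2Z,5S,6E)-5-[(2R,5S)-5-bromo-2,6,6-trimethyloxan-2-yl]-2-methylocta-2,6-dien-1-ol
Conditions: i-Bu2AlH (2.5 equiv), CH2Cl2, −78 °C
Reagents that add atoms: none
Why: 1,2-Reduction of the enoate with i-Bu2AlH to the allylic alcohol without change of the alkene geometry.

Step 9
Reactants: 14 (2Z,5S,6E)-5-[(2R,5S)-5-bromo-2,6,6-trimethyloxan-2-yl]-2-methylocta-2,6-dien-1-ol
Product: 15 (2R,3R,5S,6E)-3-bromo-5-[(2R,5S)-5-bromo-2,6,6-trimethyloxan-2-yl]-2-chloro-2-methyloct-6-en-1-ol
Conditions: NBS (1.1 equiv), ClTi(OiPr)3 (1.1 equiv), chiral tridentate Schiff-base ligand (salicylaldimine of a 1,1-diaryl-2-amino alcohol, 20 mol%), hexanes, −20 °C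
Reagents that add atoms: N-bromosuccinimide O=C1CCC(=O)N1Br; chlorotitanium triisopropoxide CC(C)O[Ti](Cl)(OC(C)C)OC(C)C
Why: Titanium-mediated enantioselective bromochlorination of an allylic alcohol, in which the alkoxide binds to the chiral titanium complex, NBS delivers bromine to one face of the trisubstituted alkene and titanium-bound chloride opens the bromonium ion anti at the tertiary carbon C4' (Markovnikov), so that C3' and C4' should arise by catalyst-controlled anti addition to the (Z)-alkene while the unactivated propenyl group reacts more slowly.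

Step 10
Reactants: 15 (2R,3R,5S,6E)-3-bromo-5-[(2R,5S)-5-bromo-2,6,6-trimethyloxan-2-yl]-2-chloro-2-methyloct-6-en-1-ol
Product: 16 (2R,3R,5S,6E)-3-bromo-5-[(2R,5S)-5-bromo-2,6,6-trimethyloxan-2-yl]-2-chloro-2-methyloct-6-enal
Conditions: Dess–Martin periodinane, pyridine, CH2Cl2, 0 °C to rt
Reagents that add atoms: none
Why: Dess–Martin oxidation under buffered conditions, after which the α-chloro aldehyde cannot enolise or epimerise because its α-carbon (C4') is quaternary.

Step 11
Reactants: 16 (2R,3R,5S,6E)-3-bromo-5-[(2R,5S)-5-bromo-2,6,6-trimethyloxan-2-yl]-2-chloro-2-methyloct-6-enal; 17 methyltriphenylphosphonium bromide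
Product: 18 (2R,5S)-5-bromo-2-[(2E,4S,6R,7R)-6-bromo-7-chloro-7-methylnona-2,8-dien-4-yl]-2,6,6-trimethyloxane
Conditions: 17, KN(SiMe3)2, THF, 0 °C; then 16, −78 to 0 °C
Reagents that add atoms: methyltriphenylphosphonium bromide C[P+](c1ccccc1)(c1ccccc1)c1ccccc1.[Br-]
Why: Wittig methylenation with the non-stabilised ylide at low temperature, where addition to the aldehyde should outrun elimination of HBr or HCl and no stereocentre can be lost because C4' bears no hydrogen.

Step 12
Reactants: 18 (2R,5S)-5-bromo-2-[(2E,4S,6R,7R)-6-bromo-7-chloro-7-methylnona-2,8-dien-4-yl]-2,6,6-trimethyloxane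
Product: 19 (2R,5S)-5-bromo-2-[(1S,4R,5R)-5-bromo-4-chloro-4-methylcyclohex-2-en-1-yl]-2,6,6-trimethyloxane
Conditions: second-generation Hoveyda–Grubbs catalyst (5–10 mol%), toluene (0.005 M), 60 °C, argon purge
Reagents that add atoms: none
Why: Ring-closing olefin metathesis by the Chauvin mechanism: the ruthenium carbene exchanges onto the terminal vinyl group at C4', adds across the propenyl double bond at C1' in a [2+2] step, and the ruthenacyclobutane opens to release propene and the C5'=C6' double bond. The closest known reaction type is ring-closing metathesis of 1,7-dienes to cyclohexenes with a fully substituted allylic carbon, including substrates that carry allylic and alkyl halides. Ring B closes as a six-membered carbocycle by alkene–alkene metathesis at C5'–C6', with the chain folded so that the ring A substituent at C1', the C3' bromine and the C4' chlorine sit pseudo-equatorial. No stereocentre is formed: C1', C3' and C4' enter with their final configuration and are not touched, since C5' and C6' are not stereogenic and C4' has no hydrogen. The step needs cyclisation to win over oligomerisation and the C–Cl and C–Br bonds to survive; high dilution, the fact that 18 holds only these two alkenes in a 1,7-relationship, the branching at C1' and C4' that favours folding, and the neutral, functional-group-tolerant catalyst should secure this.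

Step 13
Reactants: 19 (2R,5S)-5-bromo-2-[(1S,4R,5R)-5-bromo-4-chloro-4-methylcyclohex-2-en-1-yl]-2,6,6-trimethyloxane
Product: 20 deoxycaespitol, (3S,6R)-3-bromo-6-[(1R,3R,4R)-3-bromo-4-chloro-4-methylcyclohexyl]-2,2,6-trimethyloxane
Conditions: 2-nitrobenzenesulfonohydrazide (excess, in portions), Et3N, CH2Cl2, rt
Reagents that add atoms: none
Why: Diimide reduction, a concerted syn transfer of two hydrogen atoms from HN=NH to the cis-disubstituted ring alkene under neutral conditions, which should leave the allylic tertiary chloride, both secondary bromides and all five stereocentres untouched and creates no new stereocentre.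

**Compound list**

1 | (R)-(−)-linalool, (3R)-3,7-dimethylocta-1,6-dien-3-ol | CC(C)=CCC[C@@](C)(O)C=C | starting material
2 | (3S,6R)-3-bromo-6-ethenyl-2,2,6-trimethyloxane | CC1(C)O[C@@](C)(C=C)CC[C@@H]1Br | intermediate
3 | ozonide, 3-[(2R,5S)-5-bromo-2,6,6-trimethyloxan-2-yl]-1,2,4-trioxolane (both epimers at the trioxolane carbon) | CC1(C)O[C@@](C)(C2OCOO2)CC[C@@H]1Br | intermediate
4 | (2R,5S)-5-bromo-2,6,6-trimethyloxane-2-carbaldehyde | CC1(C)O[C@@](C)(C=O)CC[C@@H]1Br | intermediate
5 | 1-(triphenyl-λ5-phosphanylidene)propan-2-one | CC(=O)C=P(c1ccccc1)(c1ccccc1)c1ccccc1 | starting material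
6 | (3E)-4-[(2R,5S)-5-bromo-2,6,6-trimethyloxan-2-yl]but-3-en-2-one | CC1(C)O[C@@](C)(/C=C/C(C)=O)CC[C@@H]1Br | intermediate
7 | (2S,3E)-4-[(2R,5S)-5-bromo-2,6,6-trimethyloxan-2-yl]but-3-en-2-ol | CC1(C)O[C@@](C)(/C=C/[C@H](C)O)CC[C@@H]1Br | intermediate
8 | triethyl orthoacetate, 1,1,1-triethoxyethane | CCOC(C)(OCC)OCC | starting material
9 | ketene acetal, (2R,5S)-5-bromo-2-[(1E,3S)-3-(1-ethoxyethenyloxy)but-1-en-1-yl]-2,6,6-trimethyloxane | CC1(C)O[C@@](C)(/C=C/[C@H](C)OC(=C)OCC)CC[C@@H]1Br | intermediate
10 | ethyl (3S,4E)-3-[(2R,5S)-5-bromo-2,6,6-trimethyloxan-2-yl]hex-4-enoate | CC1(C)O[C@@](C)([C@@H](CC(=O)OCC)/C=C/C)CC[C@@H]1Br | intermediate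
11 | (3S,4E)-3-[(2R,5S)-5-bromo-2,6,6-trimethyloxan-2-yl]hex-4-enal | CC1(C)O[C@@](C)([C@@H](CC=O)/C=C/C)CC[C@@H]1Br | intermediate
12 | ethyl 2-[bis(2,2,2-trifluoroethoxy)phosphoryl]propanoate | CCOC(=O)C(C)P(=O)(OCC(F)(F)F)OCC(F)(F)F | starting material
13 | ethyl (2Z,5S,6E)-5-[(2R,5S)-5-bromo-2,6,6-trimethyloxan-2-yl]-2-methylocta-2,6-dienoate | CC1(C)O[C@@](C)([C@@H](C/C=C(/C)C(=O)OCC)/C=C/C)CC[C@@H]1Br | intermediate
14 | (2Z,5S,6E)-5-[(2R,5S)-5-bromo-2,6,6-trimethyloxan-2-yl]-2-methylocta-2,6-dien-1-ol | CC1(C)O[C@@](C)([C@@H](C/C=C(/C)CO)/C=C/C)CC[C@@H]1Br | intermediate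
15 | (2R,3R,5S,6E)-3-bromo-5-[(2R,5S)-5-bromo-2,6,6-trimethyloxan-2-yl]-2-chloro-2-methyloct-6-en-1-ol | CC1(C)O[C@@](C)([C@@H](C[C@@H](Br)[C@](C)(Cl)CO)/C=C/C)CC[C@@H]1Br | intermediate
16 | (2R,3R,5S,6E)-3-bromo-5-[(2R,5S)-5-bromo-2,6,6-trimethyloxan-2-yl]-2-chloro-2-methyloct-6-enal | CC1(C)O[C@@](C)([C@@H](C[C@@H](Br)[C@](C)(Cl)C=O)/C=C/C)CC[C@@H]1Br | intermediate
17 | methyltriphenylphosphonium bromide | C[P+](c1ccccc1)(c1ccccc1)c1ccccc1.[Br-] | starting material
18 | (2R,5S)-5-bromo-2-[(2E,4S,6R,7R)-6-bromo-7-chloro-7-methylnona-2,8-dien-4-yl]-2,6,6-trimethyloxane | CC1(C)O[C@@](C)([C@@H](C[C@@H](Br)[C@](C)(Cl)C=C)/C=C/C)CC[C@@H]1Br | intermediate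
19 | (2R,5S)-5-bromo-2-[(1S,4R,5R)-5-bromo-4-chloro-4-methylcyclohex-2-en-1-yl]-2,6,6-trimethyloxane | CC1(C)O[C@@](C)([C@@H]2C=C[C@@](C)(Cl)[C@H](Br)C2)CC[C@@H]1Br | intermediate
20 | deoxycaespitol, (3S,6R)-3-bromo-6-[(1R,3R,4R)-3-bromo-4-chloro-4-methylcyclohexyl]-2,2,6-trimethyloxane | CC1(C)O[C@@](C)([C@@H]2CC[C@@](C)(Cl)[C@H](Br)C2)CC[C@@H]1Br | target

Total step count: 13. Longest linear sequence: 13 steps (1 to 20).

**Steps most likely to fail**

Step 9. What may go wrong: bromonium formation at the propenyl group instead of the allylic alcohol alkene, chloride delivery to the secondary instead of the tertiary carbon, or facial control by the catalyst that is too weak against the bias of the C1' stereocentre. Fallback: the halogens are introduced one at a time through an epoxide; it sets out from 14 and comes back at 15. Epoxidation of 14 with Ti(OiPr)4, D-(−)-diethyl tartrate and t-BuOOH (4 Å molecular sieves, CH2Cl2, −20 °C; Sharpless asymmetric epoxidation, which leaves the propenyl group alone) should give the epoxy alcohol [(2R,3S)-3-{(2S,3E)-2-[(2R,5S)-5-bromo-2,6,6-trimethyloxan-2-yl]pent-3-en-1-yl}-2-methyloxiran-2-yl]methanol F1. Chelation-directed opening at the secondary carbon with MgBr2·OEt2 (Et2O, −20 °C) puts bromine on C3' with inversion and gives (2R,3R,5S,6E)-3-bromo-5-[(2R,5S)-5-bromo-2,6,6-trimethyloxan-2-yl]-2-methyloct-6-ene-1,2-diol F2. Ac2O and pyridine acetylate only the primary hydroxyl to give [(2R,3R,5S,6E)-3-bromo-5-[(2R,5S)-5-bromo-2,6,6-trimethyloxan-2-yl]-2-hydroxy-2-methyloct-6-en-1-yl] acetate F3. SOCl2 and pyridine (CH2Cl2, −20 °C) then ionise the tertiary chlorosulfite with participation of the anti bromine, and chloride opens the bromonium ion at the tertiary carbon with net retention to give [(2R,3R,5S,6E)-3-bromo-5-[(2R,5S)-5-bromo-2,6,6-trimethyloxan-2-yl]-2-chloro-2-methyloct-6-en-1-yl] acetate F4. i-Bu2AlH at −78 °C removes the acetate and returns 15.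

Step 12. What may go wrong: slow loading of the catalyst on two hindered alkenes (one on a quaternary carbon, one on the branched C1'), catalyst decay before ring closure, and ruthenium-induced loss of the allylic chloride on prolonged heating. Fallback: a relay tether brings the metal to the hindered site; it sets out from 16 and comes back at 19. Aldehyde 16 is treated with the ylide from (hex-5-en-1-yl)triphenylphosphonium bromide and KN(SiMe3)2 (THF, −78 °C) in place of step 11, which should give the relay triene (2R,5S)-5-bromo-2-[(2E,4S,6R,7R,8Z)-6-bromo-7-chloro-7-methyltetradeca-2,8,13-trien-4-yl]-2,6,6-trimethyloxane F5. With second-generation Grubbs catalyst (CH2Cl2, 40 °C) the ruthenium loads on the unhindered terminal alkene, expels cyclopentene and is thereby placed on C5', from where it closes ring B onto the propenyl group to give 19.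

Step 1. What may go wrong: competing 5-exo closure to oxolanes and lack of facial discrimination at C3 (vinyl and methyl at C6 are of similar size), so that much of the material is diverted to isomers. Fallback: ring A formation is run as a recycling loop instead of a single pass; it sets out from 1 and comes back at 1. The unwanted C3 epimer (3R,6R)-3-bromo-6-ethenyl-2,2,6-trimethyloxane F6, separated from 2, is stirred with Zn dust in EtOH/AcOH. Reductive β-elimination of the bromo ether (Boord type) reopens the ring and returns 1 with C6 untouched, which is cyclised again.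

**Further compounds**

F1 | step 9 | [(2R,3S)-3-{(2S,3E)-2-[(2R,5S)-5-bromo-2,6,6-trimethyloxan-2-yl]pent-3-en-1-yl}-2-methyloxiran-2-yl]methanol | CC1(C)O[C@@](C)([C@@H](C[C@@H]2O[C@]2(C)CO)/C=C/C)CC[C@@H]1Br
F2 | step 9 | (2R,3R,5S,6E)-3-bromo-5-[(2R,5S)-5-bromo-2,6,6-trimethyloxan-2-yl]-2-methyloct-6-ene-1,2-diol | CC1(C)O[C@@](C)([C@@H](C[C@@H](Br)[C@](C)(O)CO)/C=C/C)CC[C@@H]1Br
F3 | step 9 | [(2R,3R,5S,6E)-3-bromo-5-[(2R,5S)-5-bromo-2,6,6-trimethyloxan-2-yl]-2-hydroxy-2-methyloct-6-en-1-yl] acetate | CC1(C)O[C@@](C)([C@@H](C[C@@H](Br)[C@](C)(O)COC(C)=O)/C=C/C)CC[C@@H]1Br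
F4 | step 9 | [(2R,3R,5S,6E)-3-bromo-5-[(2R,5S)-5-bromo-2,6,6-trimethyloxan-2-yl]-2-chloro-2-methyloct-6-en-1-yl] acetate | CC1(C)O[C@@](C)([C@@H](C[C@@H](Br)[C@](C)(Cl)COC(C)=O)/C=C/C)CC[C@@H]1Br
F5 | step 12 | (2R,5S)-5-bromo-2-[(2E,4S,6R,7R,8Z)-6-bromo-7-chloro-7-methyltetradeca-2,8,13-trien-4-yl]-2,6,6-trimethyloxane | CC1(C)O[C@@](C)([C@@H](C[C@@H](Br)[C@](C)(Cl)/C=C\CCCC=C)/C=C/C)CC[C@@H]1Br
F6 | step 1 | (3R,6R)-3-bromo-6-ethenyl-2,2,6-trimethyloxane | CC1(C)O[C@@](C)(C=C)CC[C@H]1Br
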